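A direct plan would close the ring from the acyclic keto aldehyde 2,2-dimethyl-6-oxoheptanal A1 by a chiral-carbene benzoin cyclisation to (R)-2-hydroxy-2,6,6-trimethylcyclohexanone A2,
add metalated (E)-3-methylpent-2-en-4-yn-1-ol to the ketone to give the enyne triol A3, reduce the alkyne, make the C15 phosphonium salt A4 with PPh3·HBr,
and finish with two Wittig reactions (C10 dialdehyde, then a dioxolanylmethyl ylide) and acid hydrolysis of the dioxolane acetal A5.
Weakest would be the benzoin ring closure: ring formation and the C5 configuration would both hang on a carbene catalyst untested on an α-quaternary aliphatic aldehyde, after steps that only build an achiral chain.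
Next, the acetylide addition: the C6 configuration would rest on chelation control at a ketone wedged between two fully substituted carbons.
Last, the acid steps (HBr on the tertiary allylic diol, aqueous HCl on the finished heptaene): ionisation of the C6–OH next to the polyene would threaten the most precious material.

The new retrosynthesis cuts C11=C12 (Wittig), C7=C8 (Horner–Wadsworth–Emmons) and C11′=C12′ (Horner–Wadsworth–Emmons on the C10 dialdehyde), and traces both ring C–O bonds to the C5=C6 double bond of β-cyclocitral.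
Feature used: C5 and C6 are vicinal, fully substituted and trans-dioxygenated, and C6 carries the sp2 carbon C7; the diol is thus the anti-hydration product of a cyclogeranyl C5=C6 alkene whose allylic C7–OH can steer a tartrate–titanium epoxidation.
The carbocycle is bought and never closed; the only ring made is the C5–O–C6 oxirane (step 2), which the C7 alkoxide then opens from the rear at C6 (Payne rearrangement, step 3), so O7 ends as the C6 hydroxyl and the oxirane oxygen as the C5 hydroxyl.
No ring closure or C–C bond formation at C5 or C6 is left to chance: both carbinol centres come from one reagent-controlled oxygen transfer and one intramolecular inversion.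
Acid is used only on the achiral C12 nitrile fragment, and the aldehyde is released from a nitrile by i-Bu2AlH with neutral work-up, so the finished diol–polyene never meets acid.

Key step: step 2

Remark: positions are given in carotenoid numbering (ring C1–C6, chain C7–C15, then C15′ down to the aldehyde carbon C10′); compounds 1, 7, 12 and 13 are taken as commercial.

Step 1
Reactants: 1 β-cyclocitral (2,6,6-trimethylcyclohex-1-ene-1-carbaldehyde)
Product: 2 β-cyclogeraniol [(2,6,6-trimethylcyclohex-1-en-1-yl)methanol]
Conditions: NaBH4 (0.6 equiv), MeOH, 0 °C, 1 h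
Reagents that add atoms: none
Why: Carbonyl hydride reduction of the hindered enal should give only the allylic alcohol, since the tetrasubstituted, electron-rich C5=C6 bond does not accept hydride in the conjugate sense, and no stereocentre is formed.

Step 2
Reactants: 2 β-cyclogeraniol
Product: 3 [(1R,6R)-2,2,6-trimethyl-7-oxabicyclo[4.1.0]heptan-1-yl]methanol
Conditions: Ti(OiPr)4 (0.3 equiv), diethyl D-(–)-tartrate (0.36 equiv), t-BuOOH (2.0 equiv, anhydrous in isooctane), 4 Å molecular sieves, CH2Cl2, –20 °C, 48 h
Reagents that add atoms: tert-butyl hydroperoxide, CC(C)(C)OO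
Why: Katsuki–Sharpless asymmetric epoxidation: the allylic alkoxide of 2 and the tert-butyl peroxide bind to one titanium of the tartrate-bridged dimer, and the peroxide oxygen is passed to the C5=C6 bond inside this chiral pocket; the closest known cases are tartrate-controlled epoxidations of 2-alkylcyclohex-1-enylmethanols with tetrasubstituted double bonds. The oxirane ring (C5–O–C6) closes by concerted syn transfer of one oxygen atom to both alkene carbons, so both C–O bonds form on the same face at once. Both new stereocentres, C5 and C6, are set by the tartrate alone: the (2S,3S)-tartrate puts the oxygen on the face that makes the CH2OH-bearing oxirane carbon R, as it does throughout the 2,3-epoxy alcohol series (geraniol gives the 2R,3R epoxide with this tartrate), and the cis ring fusion then fixes the second centre as R. The only selectivity needed is enantiofacial, because 2 is achiral and has a single alkene and a single hydroxyl; the hydroxyl on C7 ties the substrate to titanium, and the substituent cis to CH2OH, where bulk erodes selectivity, is only a methyl group. Molecular sieves keep the complex dry so that sub-stoichiometric titanium should turn over despite the hindered product alkoxide.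

Step 3
Reactants: 3 [(1R,6R)-2,2,6-trimethyl-7-oxabicyclo[4.1.0]heptan-1-yl]methanol
Product: 5 (1S,2R)-1-(hydroxymethyl)-2,6,6-trimethylcyclohexane-1,2-diol, via spiro-epoxide 4 (not isolated)
Conditions: NaOH (0.5 M in H2O, 3 equiv), t-BuOH, 70 °C, 24 h
Reagents that add atoms: water, O
Why: Payne rearrangement followed by hydrolysis: the C7 alkoxide attacks C6 from the face opposite the oxirane C6–O bond (3-exo-tet, inversion at C6) to give spiro-epoxide 4, whose unhindered CH2 terminus (C7) is opened irreversibly by hydroxide, so the former O7 becomes the C6 hydroxyl trans to the untouched C5 oxygen (C5 stays R); since hydroxide cannot attack the fully substituted carbons directly, regio- and stereochemistry are fixed by the mechanism.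

Step 4
Reactants: 5 (1S,2R)-1-(hydroxymethyl)-2,6,6-trimethylcyclohexane-1,2-diol
Product: 6 (1R,2R)-1,2-dihydroxy-2,6,6-trimethylcyclohexane-1-carbaldehyde
Conditions: SO3·pyridine (3 equiv), DMSO, i-Pr2NEt (4 equiv), CH2Cl2, 0 °C, 1 h
Reagents that add atoms: none
Why: Parikh–Doering oxidation (activated DMSO) should convert only the primary alcohol, because the two tertiary hydroxyls cannot be oxidised and the reagent does not cleave 1,2-diols, and the aldehyde formed has no α-hydrogen, so C6 cannot epimerise (its descriptor changes to R only through the priority of CHO).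

Step 5
Reactants: 6 (1R,2R)-1,2-dihydroxy-2,6,6-trimethylcyclohexane-1-carbaldehyde; 7 diethyl [(2E)-3-cyano-2-methylprop-2-en-1-yl]phosphonate
Product: 9 (2E,4E)-5-[(1R,2R)-1,2-dihydroxy-2,6,6-trimethylcyclohexyl]-3-methylpenta-2,4-dienenitrile, via lithiated phosphonate 8 (not isolated)
Conditions: 7 (1.5 equiv), n-BuLi (1.45 equiv), THF, –78 °C, 30 min; then 6, –78 → 0 °C, 3 h
Reagents that add atoms: none
Why: Horner–Wadsworth–Emmons olefination: the nitrile-stabilised allylic carbanion 8 adds through its α-carbon to the aldehyde and the oxaphosphetane collapses to the E C7=C8 bond, the anion is too weakly basic to deprotonate the tertiary hydroxyls (no retro-aldol opening of the ring), the C9=C10 E geometry comes from the reagent, and any 9Z isomer formed through the delocalised anion would be removed by chromatography.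

Step 6
Reactants: 9 (2E,4E)-5-[(1R,2R)-1,2-dihydroxy-2,6,6-trimethylcyclohexyl]-3-methylpenta-2,4-dienenitrile
Product: 11 (2E,4E)-5-[(1R,2R)-1,2-dihydroxy-2,6,6-trimethylcyclohexyl]-3-methylpenta-2,4-dienal, via aluminium aldimine 10 (not isolated)
Conditions: i-Bu2AlH (3.5 equiv), CH2Cl2, –78 °C, 1 h; then moist SiO2, 0 °C
Reagents that add atoms: water, O
Why: Nitrile half-reduction: after the two hydroxyls are capped as aluminium alkoxides, one hydride adds to C≡N and the N-aluminio aldimine 10 persists at –78 °C until neutral hydrolysis on moist silica gives the dienal, without exposing the allylic tertiary C6–OH to acid or disturbing either E double bond.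

Step 7
Reactants: 12 (2E,4E,6E)-2,7-dimethylocta-2,4,6-trienedial; 13 diethyl (cyanomethyl)phosphonate
Product: 15 (2E,4E,6E,8E)-4,9-dimethyl-10-oxodeca-2,4,6,8-tetraenenitrile, via sodium cyanomethylphosphonate carbanion 14 (not isolated)
Conditions: 13 (1.0 equiv), NaH (1.0 equiv), THF, 0 °C; added slowly to 12 (3 equiv), THF, –20 → 0 °C, 2 h
Reagents that add atoms: none
Why: Horner–Wadsworth–Emmons mono-olefination: slow addition of carbanion 14 to an excess of the symmetrical dialdehyde should let only one formyl group react and give the E C11′=C12′ bond, the surplus dialdehyde is recovered, and a minor 2Z isomer would be separated at this small stage.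

Step 8
Reactants: 15 (2E,4E,6E,8E)-4,9-dimethyl-10-oxodeca-2,4,6,8-tetraenenitrile
Product: 16 (2E,4E,6E,8E)-10-hydroxy-4,9-dimethyldeca-2,4,6,8-tetraenenitrile
Conditions: NaBH4 (0.5 equiv), MeOH/THF, –20 °C, 30 min
Reagents that add atoms: none
Why: Borohydride 1,2-reduction of the conjugated aldehyde at low temperature should leave the conjugated nitrile and the four E double bonds untouched.

Step 9
Reactants: 16 (2E,4E,6E,8E)-10-hydroxy-4,9-dimethyldeca-2,4,6,8-tetraenenitrile
Product: 17 [(2E,4E,6E,8E)-9-cyano-2,7-dimethylnona-2,4,6,8-tetraen-1-yl]triphenylphosphonium bromide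
Conditions: PPh3·HBr (1.05 equiv), MeOH, 0 °C → rt, 12 h
Reagents that add atoms: triphenylphosphine hydrobromide, [Br-].[PH+](c1ccccc1)(c1ccccc1)c1ccccc1
Why: Acid-mediated allylic substitution of the primary polyenylic alcohol by triphenylphosphine (the usual phosphonium salt formation of carotenoid building blocks) is run here on the achiral, diol-free chain fragment, where the acid can do no harm, and the thermodynamic E geometry is kept.

Step 10
Reactants: 17 [(2E,4E,6E,8E)-9-cyano-2,7-dimethylnona-2,4,6,8-tetraen-1-yl]triphenylphosphonium bromide; 11 (2E,4E)-5-[(1R,2R)-1,2-dihydroxy-2,6,6-trimethylcyclohexyl]-3-methylpenta-2,4-dienal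
Product: 20 (2E,4E,6E,8E,10E,12E,14E)-15-[(1R,2R)-1,2-dihydroxy-2,6,6-trimethylcyclohexyl]-4,9,13-trimethylpentadeca-2,4,6,8,10,12,14-heptaenenitrile, via phosphonium ylide 18 (not isolated), via 11Z nitrile 19 (not isolated)
Conditions: 17 (1.2 equiv), NaOMe (1.2 equiv), MeOH/CH2Cl2, 0 °C; then 11, 0 °C → rt, 4 h; then I2 (1 mol%), CH2Cl2, daylight, rt, 1 h
Reagents that add atoms: none
Why: Wittig olefination joins the nitrile-conjugated ylide 18 to dienal 11 at C11=C12 under methoxide, which is too weak a base to touch the tertiary diol, and iodine-catalysed equilibration (reversible addition of iodine atoms) should funnel the sterically strained 11Z isomer 19 into the all-E heptaene 20.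

Step 11
Reactants: 20 (2E,4E,6E,8E,10E,12E,14E)-15-[(1R,2R)-1,2-dihydroxy-2,6,6-trimethylcyclohexyl]-4,9,13-trimethylpentadeca-2,4,6,8,10,12,14-heptaenenitrile
Product: 22 (2E,4E,6E,8E,10E,12E,14E)-15-[(1R,2R)-1,2-dihydroxy-2,6,6-trimethylcyclohexyl]-4,9,13-trimethylpentadeca-2,4,6,8,10,12,14-heptaenal, via aluminium aldimine 21 (not isolated)
Conditions: i-Bu2AlH (3.5 equiv), CH2Cl2, –78 °C, 1 h; then moist SiO2, 0 °C, dark, argon
Reagents that add atoms: water, O
Why: Nitrile half-reduction with i-Bu2AlH stops at the N-aluminio aldimine 21 of the heptaenenitrile, and hydrolysis on moist silica at 0 °C releases the polyenal under neutral conditions, so the ionisable allylic C6–OH, the trans-diol and the all-E chain are not put at risk in the last step.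

Compound list
1 | β-cyclocitral (2,6,6-trimethylcyclohex-1-ene-1-carbaldehyde) | O=CC1=C(C)CCCC1(C)C | starting material
2 | β-cyclogeraniol [(2,6,6-trimethylcyclohex-1-en-1-yl)methanol] | OCC1=C(C)CCCC1(C)C | intermediate
3 | [(1R,6R)-2,2,6-trimethyl-7-oxabicyclo[4.1.0]heptan-1-yl]methanol | OC[C@]12C(C)(C)CCC[C@@]1(C)O2 | intermediate
4 | (3S,4R)-4,8,8-trimethyl-1-oxaspiro[2.5]octan-4-ol (present as its alkoxide) | O1C[C@]12C(C)(C)CCC[C@@]2(C)O | intermediate
5 | (1S,2R)-1-(hydroxymethyl)-2,6,6-trimethylcyclohexane-1,2-diol | OC[C@@]1(O)C(C)(C)CCC[C@@]1(C)O | intermediate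
6 | (1R,2R)-1,2-dihydroxy-2,6,6-trimethylcyclohexane-1-carbaldehyde | O=C[C@@]1(O)C(C)(C)CCC[C@@]1(C)O | intermediate
7 | diethyl [(2E)-3-cyano-2-methylprop-2-en-1-yl]phosphonate | CCOP(=O)(OCC)C/C(C)=C/C#N | starting material
8 | lithium salt of the α-carbanion of 7 | [Li+].CCOP(=O)(OCC)[CH-]/C(C)=C/C#N | intermediate
9 | (2E,4E)-5-[(1R,2R)-1,2-dihydroxy-2,6,6-trimethylcyclohexyl]-3-methylpenta-2,4-dienenitrile | N#C/C=C(C)/C=C/[C@@]1(O)C(C)(C)CCC[C@@]1(C)O | intermediate
10 | N-(diisobutylalumanyl) aldimine of 11, both hydroxyls as diisobutylaluminium alkoxides | CC(C)C[Al](CC(C)C)N=C/C=C(C)/C=C/[C@@]1(O[Al](CC(C)C)CC(C)C)C(C)(C)CCC[C@@]1(C)O[Al](CC(C)C)CC(C)C | intermediate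
11 | (2E,4E)-5-[(1R,2R)-1,2-dihydroxy-2,6,6-trimethylcyclohexyl]-3-methylpenta-2,4-dienal | O=C/C=C(C)/C=C/[C@@]1(O)C(C)(C)CCC[C@@]1(C)O | intermediate
12 | (2E,4E,6E)-2,7-dimethylocta-2,4,6-trienedial | O=C/C(C)=C/C=C/C=C(C)/C=O | starting material
13 | diethyl (cyanomethyl)phosphonate | CCOP(=O)(OCC)CC#N | starting material
14 | sodium salt of the carbanion of 13 | [Na+].CCOP(=O)(OCC)[CH-]C#N | intermediate
15 | (2E,4E,6E,8E)-4,9-dimethyl-10-oxodeca-2,4,6,8-tetraenenitrile | N#C/C=C/C(C)=C/C=C/C=C(C)/C=O | intermediate
16 | (2E,4E,6E,8E)-10-hydroxy-4,9-dimethyldeca-2,4,6,8-tetraenenitrile | N#C/C=C/C(C)=C/C=C/C=C(C)/CO | intermediate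
17 | [(2E,4E,6E,8E)-9-cyano-2,7-dimethylnona-2,4,6,8-tetraen-1-yl]triphenylphosphonium bromide | N#C/C=C/C(C)=C/C=C/C=C(C)/C[P+](c1ccccc1)(c1ccccc1)c1ccccc1.[Br-] | intermediate
18 | [(2E,4E,6E,8E)-9-cyano-2,7-dimethylnona-2,4,6,8-tetraenylidene]triphenylphosphorane | N#C/C=C/C(C)=C/C=C/C=C(C)/C=P(c1ccccc1)(c1ccccc1)c1ccccc1 | intermediate
19 | (2E,4E,6E,8E,10Z,12E,14E)-15-[(1R,2R)-1,2-dihydroxy-2,6,6-trimethylcyclohexyl]-4,9,13-trimethylpentadeca-2,4,6,8,10,12,14-heptaenenitrile (11Z in carotenoid numbering) | CC(/C=C/C#N)=C\C=C\C=C(C)\C=C/C=C(C)/C=C/[C@@]1(O)C(C)(C)CCC[C@@]1(C)O | intermediate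
20 | (2E,4E,6E,8E,10E,12E,14E)-15-[(1R,2R)-1,2-dihydroxy-2,6,6-trimethylcyclohexyl]-4,9,13-trimethylpentadeca-2,4,6,8,10,12,14-heptaenenitrile | CC(/C=C/C#N)=C\C=C\C=C(C)\C=C\C=C(C)\C=C\[C@@]1(O)C(C)(C)CCC[C@@]1(C)O | intermediate
21 | N-(diisobutylalumanyl) aldimine of 22, both hydroxyls as diisobutylaluminium alkoxides | CC(/C=C/C=N[Al](CC(C)C)CC(C)C)=C\C=C\C=C(C)\C=C\C=C(C)\C=C\[C@@]1(O[Al](CC(C)C)CC(C)C)C(C)(C)CCC[C@@]1(C)O[Al](CC(C)C)CC(C)C | intermediate
22 | (2E,4E,6E,8E,10E,12E,14E)-15-[(1R,2R)-1,2-dihydroxy-2,6,6-trimethylcyclohexyl]-4,9,13-trimethylpentadeca-2,4,6,8,10,12,14-heptaenal, i.e. (5R,6R)-5,6-dihydroxy-5,6-dihydro-10′-apo-β-caroten-10′-al | CC(/C=C/C=O)=C\C=C\C=C(C)\C=C\C=C(C)\C=C\[C@@]1(O)C(C)(C)CCC[C@@]1(C)O | target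

Total step count: 11. Longest linear sequence: 8 steps (steps 1–6, 10 and 11); the C12 nitrile branch (steps 7–9) adds 3.

Steps most likely to fail:

Step 3. The internal displacement at the fully substituted C6 may be too slow, so that 3 is recovered or degrades on long heating in base. The fallback sets out from 2: the epoxidation would be run with diethyl L-(+)-tartrate to give the enantiomeric epoxy alcohol [(1S,6S)-2,2,6-trimethyl-7-oxabicyclo[4.1.0]heptan-1-yl]methanol F1, which would then be opened with dilute HClO4 in THF/H2O at 0 °C. Water should attack the tertiary C5 with inversion, because C6 is shielded by the gem-dimethyl group and deactivated by the neighbouring CH2OH, while C6 keeps its oxygen; this should give the same triol, and the route is rejoined at 5.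

Step 5. The α-hydroxy aldehyde may suffer retro-aldol ring opening or acyloin-type ring expansion in contact with the basic carbanion before it is olefinated. The fallback sets out from 6: a base-free Wittig reaction with the neutral stabilised ylide Ph3P=CHC(O)CH3 (toluene, 80 °C) would give the enone (E)-4-[(1R,2R)-1,2-dihydroxy-2,6,6-trimethylcyclohexyl]but-3-en-2-one F2, and a Horner–Wadsworth–Emmons reaction of this ketone with carbanion 14 (from 13 and NaH), with separation of the 2E isomer, rejoins the route at 9.

Step 10. Ylide 18 is stabilised through four double bonds by the nitrile and may add only sluggishly to dienal 11, leaving aldehyde unconsumed. The fallback sets out from 16: bromination (PBr3, Et2O, –10 °C) would give (2E,4E,6E,8E)-10-bromo-4,9-dimethyldeca-2,4,6,8-tetraenenitrile F3, and a Michaelis–Arbuzov reaction of this bromide with P(OEt)3 would then give diethyl [(2E,4E,6E,8E)-9-cyano-2,7-dimethylnona-2,4,6,8-tetraen-1-yl]phosphonate F4, whose sodium carbanion (NaH, THF) is the more nucleophilic partner and should give the E alkene with 11 in a Horner–Wadsworth–Emmons reaction, rejoining the route at 20.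

Further compounds
F1 | step 3 | [(1S,6S)-2,2,6-trimethyl-7-oxabicyclo[4.1.0]heptan-1-yl]methanol | OC[C@@]12C(C)(C)CCC[C@]1(C)O2
F2 | step 5 | (E)-4-[(1R,2R)-1,2-dihydroxy-2,6,6-trimethylcyclohexyl]but-3-en-2-one | CC(=O)/C=C/[C@@]1(O)C(C)(C)CCC[C@@]1(C)O
F3 | step 10 | (2E,4E,6E,8E)-10-bromo-4,9-dimethyldeca-2,4,6,8-tetraenenitrile | N#C/C=C/C(C)=C/C=C/C=C(C)/CBr
F4 | step 10 | diethyl [(2E,4E,6E,8E)-9-cyano-2,7-dimethylnona-2,4,6,8-tetraen-1-yl]phosphonate | N#C/C=C/C(C)=C/C=C/C=C(C)/CP(=O)(OCC)OCC
A1 | direct plan | 2,2-dimethyl-6-oxoheptanal | CC(=O)CCCC(C)(C)C=O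
A2 | direct plan | (R)-2-hydroxy-2,6,6-trimethylcyclohexan-1-one | O=C1C(C)(C)CCC[C@@]1(C)O
A3 | direct plan | (1S,2R)-1-[(E)-5-hydroxy-3-methylpent-3-en-1-yn-1-yl]-2,6,6-trimethylcyclohexane-1,2-diol | OC/C=C(C)/C#C[C@@]1(O)C(C)(C)CCC[C@@]1(C)O
A4 | direct plan | [(2E,4E)-5-[(1R,2R)-1,2-dihydroxy-2,6,6-trimethylcyclohexyl]-3-methylpenta-2,4-dien-1-yl]triphenylphosphonium bromide | C(/C=C(C)/C=C/[C@@]1(O)C(C)(C)CCC[C@@]1(C)O)[P+](c1ccccc1)(c1ccccc1)c1ccccc1.[Br-]
A5 | direct plan | 2-[(1E,3E,5E,7E,9E,11E,13E)-14-[(1R,2R)-1,2-dihydroxy-2,6,6-trimethylcyclohexyl]-3,8,12-trimethyltetradeca-1,3,5,7,9,11,13-heptaen-1-yl]-1,3-dioxolane | C1COC(/C=C/C(C)=C/C=C/C=C(C)/C=C/C=C(C)/C=C/[C@@]2(O)C(C)(C)CCC[C@@]2(C)O)O1
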